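Flavone numbering is used throughout: O1, C2, C3, C4, C4a, C5–C8, C8a; ring B is C1'–C6'; C9 is the CH2 on C3 and C10 the O-bearing CH; the pyran atoms are O7, C2'', C3'', C4''. PMB is 4-methoxybenzyl, TES is triethylsilyl.

## Analysis of the target

The target is a flavone (ring A, pyranone ring C, ring B) with two further rings. A 2,2-dimethyl-2H-pyran is fused angularly across C7–C8 of ring A (oxygen on C7, the CH=CH carbon on C8). A seven-membered oxepine links C3 to the 2'-oxygen of ring B through C9H2 and C10H. C10 is the only stereocentre; it is R and carries the 2-hydroxypropan-2-yl group, so only absolute configuration has to be set and then kept. The sensitive groups are the chromene double bond (no hydrogenolysis, no strong acid), the tertiary alcohol next to the stereocentre, and two phenols (5-OH chelated to C4=O, 4'-OH). The difficulties are the tetrasubstituted C2=C3 bond shared by the pyranone and the oxepine, the seven-membered ring, the angular rather than linear pyran, and the direction of pyranone closure on a ring A whose two ortho positions are both oxygenated in the product. The strategy rests on one feature: C2, C3 and C4 form a three-carbon unit oxygenated at both ends, which maps onto C3, C4 and C5 of an isoxazole, and C2–C3 is the bond common to pyranone and oxepine. A cycloaddition that builds this isoxazole across a tether from the 2'-oxygen therefore closes the oxepine in the same event.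

## Retrosynthetic reasoning

**25 to 24.** The two phenols are masked as PMB ethers in 24. Benzyl-type groups that need hydrogenolysis are excluded by the chromene double bond, and PMB ethers of carbonyl-conjugated phenols ionise under mild acid. Deprotection is therefore the last operation.

**24 to 23.** The O1–C8a bond is cut. In 23 ring A carries a single fluorine on C8a, next to the pyran-bearing C8, and the other ortho position (C5) is already an ether. The enolate oxygen of the diketone can thus displace only that fluorine, and the pyranone can only close in the angular sense. The forward step is an intramolecular fluoride displacement ortho to an aroyl group.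

**23 to 22 to 21.** The 1,3-diketone is traced to isoxazole 21. Reductive N–O cleavage gives enaminone 22, and hydrolysis replaces the nitrogen on C2 by oxygen. The isoxazole keeps C2 and C4 at the right oxidation level through the bond-forming step without an acidic diketone being present.

**21 to 20 to 18 (key disconnection).** C2–C3 and C4–O are cut together. Nitrile oxide 20, generated from aldoxime 18, sits on ring B ortho to an ether whose chain O–C10–C9 ends at the alkyne. Addition of the dipole carbon to the proximal alkyne carbon closes both the isoxazole and the oxepine, and the tether leaves no regiochemical choice. Cutting here reduces the pentacycle to an acyclic aryl ether that holds all carbons and the stereocentre.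

**18 to 17 to 14 + 16.** The oxime comes from aldehyde 17. The C2'–O bond of 17 is cut to diol 14 and fluoroaldehyde 16. The forward fluoride displacement uses the oxygen of 14 as nucleophile, so no bond to C10 is broken and the configuration is retained. A displacement at C10 by a phenol would instead require an SN2 reaction next to a quaternary carbon.

**14 to 8 + 11, and 11 to 9.** The C3–C9 bond is cut between the acetylide of 8 and the terminal carbon of epoxide 11. Compound 11 is the TES ether of alkoxide 10, which forms by double methyl addition to glycidate 9; the glycidate supplies C9, C10, the carbinol carbon and the R configuration. The silyl ether blocks Payne-type rearrangement during the opening. It is removed before 14 is used, because a silyl group on the tertiary oxygen would migrate to the secondary alkoxide needed for the aryl ether.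

**8 to 7 to 5 to 4 to 1 + 2.** The alkyne of 8 comes from aldehyde 7 by one-carbon homologation. The pyran of 7 is opened to aryl propargyl ether 5 (C8–C4'' made by a [3,3] shift, O7–C2'' re-formed by oxa-6π closure). Compound 5 comes from the symmetrical difluoride 4 by replacing one fluorine with the PMB-oxy group, so the desymmetrisation itself cannot give isomers. Compound 4 is the ether of phenol 1 with alcohol 2.

**16 to 15.** The ring B electrophile is the PMB ether of phenol 15.

## Alternatives that were turned down

**Alternative 1: ring B by alkyne cyclotrimerisation.** The disconnection cuts C1'–C2', C3'–C4' and C5'–C6'. The precursor is diyne A1, a pyranochromone that already carries the C3 side chain, a silyl-capped alkyne on C2 and an ethynyl ether on the C10 oxygen. The third alkyne is the boryl alkyne A2. The rhodium salt A3, which is [Rh(cod)2]BF4, and the bisphosphine A4, which is BINAP, would together form a cationic monovalent rhodium catalyst. On it the two tethered alkynes would couple oxidatively and A2 would insert, giving A5 with ring B and the oxepine closed together.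

- For it: ring A, the pyran and the pyranone are settled before the key step, so no fluoride-dependent closure is needed. The boron substituent is a direct precursor of the 4'-OH.
- Against it: the ethynyl ether of a hindered secondary alcohol is hard to make and fragments by a retro-ene pathway on mild heating. The position of boron (C4' and not C5') depends only on steric steering by the silyl group, which must then be removed. A1 is itself a long build, since it needs a 3-alkylated 2-alkynylchromone carrying the stereocentre. Boron oxidation, desilylation and two deprotections follow the key step.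
- Comparison: on the security of the ring A and pyranone regiochemistry this alternative is stronger. The chosen route offers instead robust acyclic precursors and a key step whose regiochemistry is fixed by connectivity, not by steric tuning.

**Alternative 2: late angular pyran by prenal condensation and oxa-6π closure.** The disconnection cuts C8–C4'' and O7–C2''. The 5,7-dihydroxy oxepinoflavone A6 would condense at C8 with the enal A7, which is 3-methylbut-2-enal, under catalysis by the ammonium salt A8, which is ethylenediammonium diacetate. The resulting dienone would close to the pyran, giving A9, the 4'-MOM ether of the target.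

- For it: the acid- and hydrogenation-sensitive chromene appears last, so earlier steps have full freedom in protecting groups. Only one deprotection remains.
- Against it: A6 offers C6 and C8 as nucleophilic carbons, and nothing in its structure enforces C8, so linear and angular pyrans are both expected. The pentacyclic core of A6 with its stereocentre still has to be made, so this is an end game and not a solution to the core.
- Comparison: in end-game step count and protecting-group freedom it is stronger. The chosen route fixes the angular fusion early, through the position of the single fluorine, and pays by carrying the chromene through nine further steps.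

**Alternative 3: rhodium conjugate cyclisation with enantioselective protonation.** The disconnection cuts C3–C9 and creates C10 in the same step. Boronate A10 is a flavone with boron on C3 and an acrylate on the 2'-oxygen. It would transmetalate to a hydroxo complex of monovalent rhodium formed from the dimer A11, which is [Rh(OH)(cod)]2, and the bisphosphine A4. The C3–Rh bond would add across the acrylate to close the oxepine, and the rhodium enolate would be protonated enantioselectively to give ester A12.

- For it: the stereocentre is set by catalysis, the flavone is assembled first by standard chemistry, and no fluorine is needed.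
- Against it: enantioselective protonation after rhodium 1,4-addition is established for intermolecular additions to α-substituted acrylates, not for a seven-membered closure onto an α-aryloxy acrylate. A 3-borylchromone is prone to protodeboronation. The new centre in A12 is α to an ester and bears an aryloxy group, so it epimerises easily. Converting the ester to the tertiary carbinol needs two additions of a basic methyl nucleophile in the presence of the pyranone carbonyl.
- Comparison: it is stronger in elegance and in independence from the chiral pool. The chosen route offers configurational security: C10 comes from a glycidate, the carbinol is installed first, and the centre is never α to a carbonyl.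

Key step: step 10

Assumption: 2,6-difluoro-4-hydroxybenzaldehyde (1) is taken as a commercial building block. Diketone 23 is drawn in the diketo form; it should exist as keto–enol tautomers and C3 epimers, which is without consequence because C3 becomes sp2 in step 13.

## Route

Step 1
Reactants: 1 2,6-difluoro-4-hydroxybenzaldehyde; 2 2-methylbut-3-yn-2-ol
Product: 4 2,6-difluoro-4-[(2-methylbut-3-yn-2-yl)oxy]benzaldehyde, via propargylic trifluoroacetate 3 (not isolated)
Conditions: 2, (CF3CO)2O, DBU, MeCN, −5 °C; then 1, DBU, CuCl2·2H2O (cat.), MeCN, −5 → 0 °C
Reagents that add atoms: none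
Why: Copper-catalysed propargylic substitution of an in situ trifluoroacetate by a phenoxide (Godfrey-type aryl propargyl ether synthesis); the acidic, electron-poor phenol is a good partner and the formyl group is tolerated.

Step 2
Reactants: 4 2,6-difluoro-4-[(2-methylbut-3-yn-2-yl)oxy]benzaldehyde
Product: 5 2-fluoro-6-[(4-methoxybenzyl)oxy]-4-[(2-methylbut-3-yn-2-yl)oxy]benzaldehyde
Conditions: 4-methoxybenzyl alcohol (1.0 equiv), NaH, THF, 0 °C → rt
Reagents that add atoms: 4-methoxybenzyl alcohol, COc1ccc(CO)cc1
Why: Nucleophilic aromatic substitution (addition–elimination) of a fluoride ortho to the formyl group; the two fluorines are equivalent, so no regioisomer can form, and the new alkoxy donor should deactivate the ring against a second substitution.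

Step 3
Reactants: 5 2-fluoro-6-[(4-methoxybenzyl)oxy]-4-[(2-methylbut-3-yn-2-yl)oxy]benzaldehyde
Product: 7 5-fluoro-7-[(4-methoxybenzyl)oxy]-2,2-dimethyl-2H-chromene-6-carbaldehyde, via allenyl phenol 6 (not isolated)
Conditions: PhNEt2, 180 °C
Reagents that add atoms: none
Why: Aryl propargyl ether Claisen rearrangement followed by 1,5-hydrogen shift and oxa-6π electrocyclisation; the [3,3] shift should go to the ortho carbon that is para to the PMB-oxy donor and flanked only by fluorine, as 3-alkoxyphenyl propargyl ethers give 7-alkoxychromenes, which places fluorine next to the pyran-bearing carbon.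

Step 4
Reactants: 7 5-fluoro-7-[(4-methoxybenzyl)oxy]-2,2-dimethyl-2H-chromene-6-carbaldehyde
Product: 8 6-ethynyl-5-fluoro-7-[(4-methoxybenzyl)oxy]-2,2-dimethyl-2H-chromene
Conditions: dimethyl (1-diazo-2-oxopropyl)phosphonate, K2CO3, MeOH, rt
Reagents that add atoms: dimethyl (1-diazo-2-oxopropyl)phosphonate, COP(=O)(OC)C(=[N+]=[N-])C(C)=O
Why: Seyferth–Gilbert homologation in the Ohira–Bestmann variant (olefination to a diazoalkene, loss of N2, 1,2-hydrogen shift of the alkylidene carbene); carbonate in methanol at room temperature is too weak a nucleophile system to displace a fluoride activated by a single formyl group.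

Step 5
Reactants: 9 methyl (2R)-oxirane-2-carboxylate
Product: 11 triethyl({2-[(2R)-oxiran-2-yl]propan-2-yl}oxy)silane, via lithium alkoxide 10 (not isolated)
Conditions: MeLi (2.2 equiv), THF, −78 °C; then Et3SiCl (2.3 equiv), DMPU, −78 °C → rt
Reagents that add atoms: methyllithium, [Li]C; chlorotriethylsilane, CC[Si](Cl)(CC)CC
Why: Double addition of the organolithium to the ester through the methyl ketone, with the oxirane inert at low temperature without a Lewis acid, then O-silylation of the lithium alkoxide in the same flask; no bond to the stereocentre is broken, so R is carried over, and silylation avoids isolating a volatile, water-soluble epoxy alcohol that could undergo Payne rearrangement.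

Step 6
Reactants: 8 6-ethynyl-5-fluoro-7-[(4-methoxybenzyl)oxy]-2,2-dimethyl-2H-chromene; 11 triethyl({2-[(2R)-oxiran-2-yl]propan-2-yl}oxy)silane
Product: 14 (3R)-6-{5-fluoro-7-[(4-methoxybenzyl)oxy]-2,2-dimethyl-2H-chromen-6-yl}-2-methylhex-5-yne-2,3-diol, via lithium acetylide 12 (not isolated), via silyl ether 13 (not isolated)
Conditions: 8, n-BuLi, THF, −78 °C; BF3·OEt2; 11, −78 °C; aq. NH4Cl; then Bu4NF, THF, rt
Reagents that add atoms: none
Why: Yamaguchi–Hirao alkynylation, an SN2 opening of the BF3-activated epoxide at its unsubstituted CH2 carbon, so the C–O bond at the stereocentre is untouched and R is retained; fluoride then removes the TES group so that no silyl group can migrate onto the secondary alkoxide used in step 8.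

Step 7
Reactants: 15 2-fluoro-4-hydroxybenzaldehyde
Product: 16 2-fluoro-4-[(4-methoxybenzyl)oxy]benzaldehyde
Conditions: 4-methoxybenzyl chloride, K2CO3, DMF, rt
Reagents that add atoms: 4-methoxybenzyl chloride, COc1ccc(CCl)cc1
Why: Williamson ether synthesis on a phenoxide stabilised by the para formyl group; carbonate at room temperature should not displace the fluoride.

Step 8
Reactants: 14 (3R)-6-{5-fluoro-7-[(4-methoxybenzyl)oxy]-2,2-dimethyl-2H-chromen-6-yl}-2-methylhex-5-yne-2,3-diol; 16 2-fluoro-4-[(4-methoxybenzyl)oxy]benzaldehyde
Product: 17 2-{[(3R)-6-{5-fluoro-7-[(4-methoxybenzyl)oxy]-2,2-dimethyl-2H-chromen-6-yl}-2-hydroxy-2-methylhex-5-yn-3-yl]oxy}-4-[(4-methoxybenzyl)oxy]benzaldehyde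
Conditions: 14, NaH (1.05 equiv), DMF, 0 °C; then 16, 0 °C → rt
Reagents that add atoms: none
Why: Nucleophilic aromatic substitution of the fluoride ortho to the formyl group by the secondary alkoxide, which is less hindered than the tertiary one; the oxygen of 14 is the nucleophile, so the C10–O bond is not broken and the R configuration is retained.

Step 9
Reactants: 17 aryl ether aldehyde
Product: 18 (E)-aldoxime of 17
Conditions: NH2OH·HCl, NaOAc, EtOH/H2O, rt
Reagents that add atoms: hydroxylamine (as hydrochloride), NO
Why: Oxime condensation of an aryl aldehyde under buffered conditions; the E isomer is the usual product and the geometry is irrelevant for the next step.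

Step 10
Reactants: 18 (E)-aldoxime
Product: 21 isoxazole-fused dihydrobenzoxepine carrying the fluorochromenyl group on the isoxazole carbon bonded to oxygen (R at C10; both phenols as PMB ethers), via hydroximoyl chloride 19 (not isolated), via nitrile oxide 20 (not isolated)
Conditions: aq. NaOCl (1.5 equiv), CH2Cl2, 0 °C → rt, slow addition of 18, final concentration about 5 mM
Reagents that add atoms: none
Why: Hypochlorite chlorinates the aldoxime carbon to 19 and the aqueous base removes HCl to give nitrile oxide 20, which adds to the tethered alkyne in a concerted, asynchronous (3+2) cycloaddition: the dipole carbon (C2) bonds to the alkyne carbon next to the CH2 group (C3) and the dipole oxygen bonds to the aryl-bearing alkyne carbon (C4). The closest known reaction type is the intramolecular nitrile oxide–alkyne cycloaddition of O-alkynyl salicylaldoximes, which gives isoxazole-fused benzopyrans and benzoxepines. The isoxazole ring is closed by the cycloaddition itself, both new bonds forming in one step; the oxepine closes in the fused mode (7-exo-dig with respect to the C2–C3 bond) because the chain C1'–C2'–O–C10–C9 already links the dipole carbon to the proximal alkyne carbon. No stereocentre is created, and C10 carries no acidic hydrogen under the mildly basic two-phase conditions, so its configuration is untouched. Regiochemistry is fixed by the tether, since the reverse orientation would need a bridged bicycle that a five-atom link cannot span. The selectivity needed is cyclisation over dimerisation to the furoxan; it is secured by generating 20 slowly at high dilution, by the ortho alkoxy group that shields the dipole, and by the bulky 2-hydroxypropan-2-yl group on C10, which favours the folded conformer. The tertiary alcohol should not add to the dipole without strong base, and without a phase-transfer catalyst the hypochlorite should not reach the chromene double bond.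

Step 11
Reactants: 21 isoxazole-fused dihydrobenzoxepine
Product: 22 (Z)-β-amino enone (NH2 on C2 and aroyl on C3 of the dihydrobenzoxepine)
Conditions: Mo(CO)6, MeCN/H2O, 80 °C
Reagents that add atoms: none
Why: Reductive N–O cleavage of an isoxazole by zerovalent molybdenum with water as the proton source, a standard unmasking to the vinylogous amide; PMB ethers, aryl fluoride and chromene are inert to it.

Step 12
Reactants: 22 (Z)-β-amino enone
Product: 23 1,3-diketone (4-aroyl-3,4-dihydro-1-benzoxepin-5(2H)-one)
Conditions: 1 M aq. HCl, THF, rt
Reagents that add atoms: water, O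
Why: Acid hydrolysis of a vinylogous amide (C-protonation at C3, addition of water to the iminium, loss of ammonia); the tetrasubstituted enaminone is twisted and should hydrolyse under dilute aqueous acid that leaves aryl PMB ethers and the chromene intact, and any hemiketal formed by the tertiary alcohol stays in equilibrium with the diketone. Removing nitrogen here prevents quinolone formation in the next step.

Step 13
Reactants: 23 1,3-diketone
Product: 24 5,4'-bis-PMB ether of the target
Conditions: K2CO3, dry DMF, 80 °C
Reagents that add atoms: none
Why: Intramolecular nucleophilic aromatic substitution of the fluoride ortho to the aroyl carbonyl by the enolate oxygen on C2 (six-membered closure, the usual chromone synthesis from 2-fluoroaryl 1,3-diketones); ring A holds one fluorine, next to the pyran-bearing carbon, so only the angular pyranone can form.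

Step 14
Reactants: 24 5,4'-bis-PMB ether of the target
Product: 25 target CNP0329736.1
Conditions: CF3CO2H (10% v/v), anisole, CH2Cl2, 0 °C
Reagents that add atoms: none
Why: Acidolysis of PMB aryl ethers by an SN1 pathway, fast here because both phenols are carbonyl-conjugated and good leaving groups; anisole traps the PMB cation by Friedel–Crafts alkylation, and short exposure at 0 °C should spare the chromene double bond and the tertiary alcohol, which is deactivated towards ionisation by the adjacent C–O bond.

## Compound list

1 | 2,6-difluoro-4-hydroxybenzaldehyde | O=Cc1c(F)cc(O)cc1F | starting material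
2 | 2-methylbut-3-yn-2-ol | CC(C)(O)C#C | starting material
3 | 2-methylbut-3-yn-2-yl trifluoroacetate | CC(C)(OC(=O)C(F)(F)F)C#C | intermediate (not isolated)
4 | 2,6-difluoro-4-[(2-methylbut-3-yn-2-yl)oxy]benzaldehyde | O=Cc1c(F)cc(OC(C)(C)C#C)cc1F | intermediate
5 | 2-fluoro-6-[(4-methoxybenzyl)oxy]-4-[(2-methylbut-3-yn-2-yl)oxy]benzaldehyde | O=Cc1c(F)cc(OC(C)(C)C#C)cc1OCc1ccc(OC)cc1 | intermediate
6 | 2-fluoro-4-hydroxy-6-[(4-methoxybenzyl)oxy]-3-(3-methylbuta-1,2-dien-1-yl)benzaldehyde | O=Cc1c(F)c(C=C=C(C)C)c(O)cc1OCc1ccc(OC)cc1 | intermediate (not isolated)
7 | 5-fluoro-7-[(4-methoxybenzyl)oxy]-2,2-dimethyl-2H-chromene-6-carbaldehyde | O=Cc1c(F)c2C=CC(C)(C)Oc2cc1OCc1ccc(OC)cc1 | intermediate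
8 | 6-ethynyl-5-fluoro-7-[(4-methoxybenzyl)oxy]-2,2-dimethyl-2H-chromene | C#Cc1c(F)c2C=CC(C)(C)Oc2cc1OCc1ccc(OC)cc1 | intermediate
9 | methyl (2R)-oxirane-2-carboxylate, methyl (R)-glycidate | COC(=O)[C@H]1CO1 | starting material
10 | lithium 2-[(2R)-oxiran-2-yl]propan-2-olate | [Li+].CC(C)([O-])[C@H]1CO1 | intermediate (not isolated)
11 | triethyl({2-[(2R)-oxiran-2-yl]propan-2-yl}oxy)silane | CC[Si](CC)(CC)OC(C)(C)[C@H]1CO1 | intermediate
12 | lithium acetylide of 8 | [Li]C#Cc1c(F)c2C=CC(C)(C)Oc2cc1OCc1ccc(OC)cc1 | intermediate (not isolated)
13 | (3R)-6-{5-fluoro-7-[(4-methoxybenzyl)oxy]-2,2-dimethyl-2H-chromen-6-yl}-2-methyl-2-[(triethylsilyl)oxy]hex-5-yn-3-ol | CC[Si](CC)(CC)OC(C)(C)[C@H](O)CC#Cc1c(F)c2C=CC(C)(C)Oc2cc1OCc1ccc(OC)cc1 | intermediate (not isolated)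
14 | (3R)-6-{5-fluoro-7-[(4-methoxybenzyl)oxy]-2,2-dimethyl-2H-chromen-6-yl}-2-methylhex-5-yne-2,3-diol | CC(C)(O)[C@H](O)CC#Cc1c(F)c2C=CC(C)(C)Oc2cc1OCc1ccc(OC)cc1 | intermediate
15 | 2-fluoro-4-hydroxybenzaldehyde | O=Cc1ccc(O)cc1F | starting material
16 | 2-fluoro-4-[(4-methoxybenzyl)oxy]benzaldehyde | O=Cc1ccc(OCc2ccc(OC)cc2)cc1F | intermediate
17 | 2-{[(3R)-6-{5-fluoro-7-[(4-methoxybenzyl)oxy]-2,2-dimethyl-2H-chromen-6-yl}-2-hydroxy-2-methylhex-5-yn-3-yl]oxy}-4-[(4-methoxybenzyl)oxy]benzaldehyde | O=Cc1ccc(OCc2ccc(OC)cc2)cc1O[C@@H](C(C)(C)O)CC#Cc1c(F)c2C=CC(C)(C)Oc2cc1OCc1ccc(OC)cc1 | intermediate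
18 | (E)-oxime of 17, the cycloaddition precursor | O/N=C/c1ccc(OCc2ccc(OC)cc2)cc1O[C@@H](C(C)(C)O)CC#Cc1c(F)c2C=CC(C)(C)Oc2cc1OCc1ccc(OC)cc1 | intermediate
19 | (Z)-N-hydroxybenzimidoyl chloride derived from 18 | O/N=C(\Cl)c1ccc(OCc2ccc(OC)cc2)cc1O[C@@H](C(C)(C)O)CC#Cc1c(F)c2C=CC(C)(C)Oc2cc1OCc1ccc(OC)cc1 | intermediate (not isolated)
20 | aryl nitrile oxide derived from 18 | [O-][N+]#Cc1ccc(OCc2ccc(OC)cc2)cc1O[C@@H](C(C)(C)O)CC#Cc1c(F)c2C=CC(C)(C)Oc2cc1OCc1ccc(OC)cc1 | intermediate (not isolated)
21 | isoxazole fused through its C3–C4 bond to a 2,3-dihydro-1-benzoxepine: isoxazole C3 on ring B C1', isoxazole C4 on the oxepine CH2, isoxazole C5 bearing 5-fluoro-7-(PMB-oxy)-2,2-dimethyl-2H-chromen-6-yl; (R)-CH(O) with 2-hydroxypropan-2-yl; PMB-oxy para to the isoxazole on ring B | COc1ccc(COc2ccc3c(c2)O[C@@H](C(C)(C)O)Cc2c-3noc2-c2c(F)c3C=CC(C)(C)Oc3cc2OCc2ccc(OC)cc2)cc1 | intermediate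
22 | [(2R)-5-amino-2-(2-hydroxypropan-2-yl)-8-[(4-methoxybenzyl)oxy]-2,3-dihydro-1-benzoxepin-4-yl]{5-fluoro-7-[(4-methoxybenzyl)oxy]-2,2-dimethyl-2H-chromen-6-yl}methanone | COc1ccc(COc2ccc3c(c2)O[C@@H](C(C)(C)O)CC(C(=O)c2c(F)c4C=CC(C)(C)Oc4cc2OCc2ccc(OC)cc2)=C3N)cc1 | intermediate
23 | (2R)-4-{5-fluoro-7-[(4-methoxybenzyl)oxy]-2,2-dimethyl-2H-chromene-6-carbonyl}-2-(2-hydroxypropan-2-yl)-8-[(4-methoxybenzyl)oxy]-3,4-dihydro-1-benzoxepin-5(2H)-one (C4 epimers and enol forms) | COc1ccc(COc2ccc3c(c2)O[C@@H](C(C)(C)O)CC(C(=O)c2c(F)c4C=CC(C)(C)Oc4cc2OCc2ccc(OC)cc2)C3=O)cc1 | intermediate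
24 | 5,4'-bis(4-methoxybenzyl) ether of the target | CC1(C)C=Cc2c(cc(OCc3ccc(OC)cc3)c3c(=O)c4c(oc23)-c2ccc(OCc3ccc(OC)cc3)cc2O[C@@H](C(C)(C)O)C4)O1 | intermediate
25 | CNP0329736.1: (10R)-5,4'-dihydroxy flavone with a 2,2-dimethylpyran fused at C7–C8 and an oxepine C3–C9H2–C10H(CMe2OH)–O–C2' | CC1(C)C=Cc2c(cc(O)c3c(=O)c4c(oc23)-c2ccc(O)cc2O[C@@H](C(C)(C)O)C4)O1 | target

## Step count and least certain steps

Total step count: 14. Longest linear sequence: 12 steps (steps 1–4, 6, 8–14).

**Step 10 (key step).** The most likely failure is that dimerisation of the nitrile oxide to the furoxan, or its decomposition, outruns a cycloaddition slowed by an internal alkyne carrying a di-ortho-substituted aryl group. Electrophilic chlorination of ring A or of the chromene double bond by hypochlorite is a second route of loss. The fallback replaces the alkyne dipolarophile by the more reactive Z-alkene and reaches the diketone without an isoxazole. It sets out from 17. Semihydrogenation over Pd/CaCO3 poisoned with Pb(OAc)2 and quinoline under H2 would give the Z-alkene aldehyde F1. Oxime formation as in step 9 would give the oxime F2. Oxidation under the conditions of step 10 would give, by intramolecular nitrile oxide–alkene cycloaddition, the fused isoxazoline F3 (cis at the two new centres, epimers relative to C10 without consequence). Mo(CO)6 in MeCN/H2O would cleave the N–O bond and hydrolyse the imine to the β-hydroxy ketone F4. Oxidation with Dess–Martin periodinane returns to the route at 23.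

**Step 3.** The risk is poor regioselectivity in the [3,3] shift: rearrangement to the ortho carbon next to the PMB-oxy group would give the linear 7-fluoro-5-alkoxy chromene, because the two ortho positions differ only by the balance of donor and steric effects. The fallback reverses the order of rearrangement and desymmetrisation. It sets out from 4, whose two ortho positions are equivalent, and heating as in step 3 would give 5,7-difluoro-2,2-dimethyl-2H-chromene-6-carbaldehyde F5. Displacement of the less hindered fluoride (C7, flanked by hydrogen, not by the ring fusion) with sodium 4-methoxybenzyl oxide returns to the route at 7. This moves the selectivity question to a steric differentiation and does not remove it.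

**Step 8.** The risk is slow substitution. The alkoxide adds reversibly to the formyl group and the para alkoxy group weakens the activation. Base-induced addition of an alkoxide to the alkyne, or arylation of the tertiary oxygen, could then compete. The fallback uses a nitrile as the activating group. It sets out from 16, which I2 in aqueous NH3/THF would convert to 2-fluoro-4-[(4-methoxybenzyl)oxy]benzonitrile F6. Substitution with the sodium alkoxide of 14 would give the aryl ether nitrile F7. Reduction with i-Bu2AlH at −78 °C and hydrolysis of the aldimine returns to the route at 17.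

**Step 14.** The risk is acid damage during deprotection: protonation or PMB-cation alkylation of the chromene double bond, or ionisation of the tertiary alcohol. The fallback avoids Brønsted acid and removes the two groups separately. It sets out from 24. MgBr2·OEt2 with Me2S would cleave the chelated 5-O-PMB ether to the 4'-mono-PMB ether F8. DDQ in wet CH2Cl2 would then remove the remaining group oxidatively and return to the route at 25.

## Further compounds

F1 | step 10 | Z-alkene analogue of aldehyde 17 | O=Cc1ccc(OCc2ccc(OC)cc2)cc1O[C@@H](C(C)(C)O)C/C=C\c1c(F)c2C=CC(C)(C)Oc2cc1OCc1ccc(OC)cc1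
F2 | step 10 | (E)-oxime of F1 | O/N=C/c1ccc(OCc2ccc(OC)cc2)cc1O[C@@H](C(C)(C)O)C/C=C\c1c(F)c2C=CC(C)(C)Oc2cc1OCc1ccc(OC)cc1
F3 | step 10 | isoxazoline-fused tetrahydrobenzoxepine (cis at the two new centres, mixture relative to C10) | COc1ccc(COc2ccc3c(c2)O[C@@H](C(C)(C)O)CC2C3=NOC2c2c(F)c3C=CC(C)(C)Oc3cc2OCc2ccc(OC)cc2)cc1
F4 | step 10 | β-hydroxy ketone: 4-[aryl(hydroxy)methyl]-3,4-dihydro-1-benzoxepin-5(2H)-one (mixture at the two new centres) | COc1ccc(COc2ccc3c(c2)O[C@@H](C(C)(C)O)CC(C(O)c2c(F)c4C=CC(C)(C)Oc4cc2OCc2ccc(OC)cc2)C3=O)cc1
F5 | step 3 | 5,7-difluoro-2,2-dimethyl-2H-chromene-6-carbaldehyde | O=Cc1c(F)cc2OC(C)(C)C=Cc2c1F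
F6 | step 8 | 2-fluoro-4-[(4-methoxybenzyl)oxy]benzonitrile | N#Cc1ccc(OCc2ccc(OC)cc2)cc1F
F7 | step 8 | nitrile analogue of aldehyde 17 | N#Cc1ccc(OCc2ccc(OC)cc2)cc1O[C@@H](C(C)(C)O)CC#Cc1c(F)c2C=CC(C)(C)Oc2cc1OCc1ccc(OC)cc1
F8 | step 14 | 4'-mono(4-methoxybenzyl) ether of the target | CC1(C)C=Cc2c(cc(O)c3c(=O)c4c(oc23)-c2ccc(OCc3ccc(OC)cc3)cc2O[C@@H](C(C)(C)O)C4)O1
A1 | alternative 1 | 2-[(trimethylsilyl)ethynyl]pyranochromone with the C3 side chain CH2–CH(OC≡CH)–CMe2(OTES), 5-MOM ether | CC1(C)C=Cc2c(cc(OCOC)c3c(=O)c(C[C@@H](OC#C)C(C)(C)O[Si](CC)(CC)CC)c(C#C[Si](C)(C)C)oc23)O1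
A2 | alternative 1 | ethynylboronic acid pinacol ester | C#CB1OC(C)(C)C(C)(C)O1
A3 | alternative 1 | [Rh(cod)2]BF4, bis(cycloocta-1,5-diene)rhodium tetrafluoroborate | [Rh+].C1=CCCC=CCC1.C1=CCCC=CCC1.F[B-](F)(F)F
A4 | alternative 1 | BINAP, 2,2'-bis(diphenylphosphino)-1,1'-binaphthyl (one atropisomer; the axis is not encoded) | c1ccc(cc1)P(c1ccccc1)c1ccc2ccccc2c1-c1c(ccc2ccccc12)P(c1ccccc1)c1ccccc1
A5 | alternative 1 | oxepinoflavone with 4'-Bpin and 6'-SiMe3, 5-MOM ether and tertiary TES ether | CC1(C)C=Cc2c(cc(OCOC)c3c(=O)c4c(oc23)-c2c([Si](C)(C)C)cc(B5OC(C)(C)C(C)(C)O5)cc2O[C@@H](C(C)(C)O[Si](CC)(CC)CC)C4)O1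
A6 | alternative 2 | 5,7-dihydroxy oxepinoflavone, 4'-MOM ether, without the pyran | Oc1cc(O)c2c(=O)c3c(oc2c1)-c1ccc(OCOC)cc1O[C@@H](C(C)(C)O)C3
A7 | alternative 2 | 3-methylbut-2-enal | CC(C)=CC=O
A8 | alternative 2 | ethylenediammonium diacetate | [NH3+]CC[NH3+].CC([O-])=O.CC([O-])=O
A9 | alternative 2 | target as its 4'-MOM ether | CC1(C)C=Cc2c(cc(O)c3c(=O)c4c(oc23)-c2ccc(OCOC)cc2O[C@@H](C(C)(C)O)C4)O1
A10 | alternative 3 | pyranoflavone with 3-Bpin and a 2'-O-(1-methoxycarbonylvinyl) ether, 5,4'-bis-MOM ether | CC1(C)C=Cc2c(cc(OCOC)c3c(=O)c(B4OC(C)(C)C(C)(C)O4)c(oc23)-c2ccc(OCOC)cc2OC(=C)C(=O)OC)O1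
A11 | alternative 3 | [Rh(OH)(cod)]2, di-μ-hydroxo-bis(cycloocta-1,5-diene)dirhodium | [Rh+].[Rh+].[OH-].[OH-].C1=CCCC=CCC1.C1=CCCC=CCC1
A12 | alternative 3 | oxepinoflavone (R)-methyl ester, 5,4'-bis-MOM ether | CC1(C)C=Cc2c(cc(OCOC)c3c(=O)c4c(oc23)-c2ccc(OCOC)cc2O[C@@H](C(=O)OC)C4)O1
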